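**Plan**
- Retrosynthesis cuts, in order: the C3–O ester; the C7=C8 double bond of ring B (back to a C7 aldehyde and a C8 methyl ketone); C11–C12 (Wittig); C9–C10 (ester-enolate Claisen); ring A goes back to dimedone.
- Forward: ring A is made first (Stork–Danheiser enone), C9 is then attached to C10, the side chain is added, ring A is oxygenated, and ring B is closed last.
- Stereochemistry: the C2 carbinol comes from a reagent-controlled CBS reduction, which also selects the C5 enantiomer. It is relayed suprafacially to C10 and, through a boat transition state, to C9. 2α-OH and 3α-O are then set on the face opposite the axial 4β/10β methyls. C13 and the acyl centre come from the chiral pool.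
- Enabling feature: C7=C8 is the only unsaturation of ring B, and C7 and C8 are reached from ring A through C6H2 (on C5) and C9H (on C10), which are cis on ring A. Opening that bond therefore leaves a 1,6-keto aldehyde on a cis-1,2-disubstituted cyclohexane that is pre-organised for reductive carbonyl coupling.

Key step: step 19

Remark: the SMILES is read as a cis-fused labdane (5β-H, 10β-CH3, 9α-H, 2α-OH, 3α-acyloxy, 13S, acyl 2S). Labdane numbering is used for all intermediates, β is the face of the C20 methyl, and racemates are written without stereodescriptors.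

**Step 1**
Reactants: 1 dimedone
Product: 2 3-ethoxy-5,5-dimethylcyclohex-2-en-1-one
Conditions: EtOH, TsOH·H2O (cat.), toluene, reflux, Dean–Stark
Reagents that add atoms: ethanol, CCO
Why: Acid-catalysed O-alkylation of the enolised 1,3-dione (vinylogous ester formation) with azeotropic removal of water.

**Step 2**
Reactants: 2 3-ethoxy-5,5-dimethylcyclohex-2-en-1-one
Product: 4 rac-6-allyl-3-ethoxy-5,5-dimethylcyclohex-2-en-1-one, via lithium dienolate 3 (not isolated)
Conditions: LiN(iPr)2, THF, −78 °C; allyl bromide, −78 → 0 °C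
Reagents that add atoms: allyl bromide, C=CCBr; lithium diisopropylamide, CC(C)N([Li])C(C)C (Li of 3)
Why: Stork–Danheiser α′-alkylation, in which kinetic deprotonation is possible only at C6 and the dienolate is alkylated there; the new centre (later C5) is racemic.

**Step 3**
Reactants: 4 rac-6-allyl-3-ethoxy-5,5-dimethylcyclohex-2-en-1-one
Product: 6 rac-4-allyl-3,5,5-trimethylcyclohex-2-en-1-one, via tertiary alcohol 5 (not isolated)
Conditions: MeLi, Et2O, −78 → 0 °C; then 1 M HCl, THF, rt
Reagents that add atoms: methyllithium, [Li]C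
Why: Stork–Danheiser transposition, in which 1,2-addition to the vinylogous ester carbonyl and acid hydrolysis/dehydration of 5 move the carbonyl to the former enol-ether carbon (later C2) and put the new methyl (C20) on the alkene.

**Step 4**
Reactants: 6 rac-4-allyl-3,5,5-trimethylcyclohex-2-en-1-one
Product: 8 rac-4-(2,2-dimethoxyethyl)-3,5,5-trimethylcyclohex-2-en-1-one, via aldehyde 7 (not isolated)
Conditions: O3, CH2Cl2/MeOH, −78 °C; Me2S; then HC(OMe)3, CeCl3·7H2O (cat.), MeOH, rt
Reagents that add atoms: ozone, O=[O+][O-] (carbonyl oxygen of 7); trimethyl orthoformate, COC(OC)OC (methoxy groups of 8)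
Why: Ozonolysis should take the electron-rich terminal alkene in preference to the electron-poor enone, and Gemal–Luche acetalisation, which is selective for aldehydes, masks C7 as its dimethyl acetal.

**Step 5**
Reactants: 8 rac-4-(2,2-dimethoxyethyl)-3,5,5-trimethylcyclohex-2-en-1-one
Product: 9 (1S,4R)-4-(2,2-dimethoxyethyl)-3,5,5-trimethylcyclohex-2-en-1-ol
Conditions: (R)-2-methyl-CBS-oxazaborolidine (C18H20BNO, 0.2 equiv), catecholborane, toluene, −78 °C; chromatography
Reagents that add atoms: none
Why: Corey–Bakshi–Shibata reduction under reagent control should give the 1S carbinol from both enantiomers, so the 4R enantiomer gives the cis alcohol 9 and the 4S enantiomer the separable trans diastereomer; at most half of 8 can be used.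

**Step 6**
Reactants: 9 (1S,4R)-4-(2,2-dimethoxyethyl)-3,5,5-trimethylcyclohex-2-en-1-ol and 10 (2-methyl-1,3-dioxolan-2-yl)acetic acid
Product: 11 (1S,4R)-4-(2,2-dimethoxyethyl)-3,5,5-trimethylcyclohex-2-en-1-yl (2-methyl-1,3-dioxolan-2-yl)acetate
Conditions: DCC, DMAP (cat.), CH2Cl2, 0 °C → rt
Reagents that add atoms: none
Why: Steglich esterification of the secondary allylic alcohol with retention at the carbinol carbon.

**Step 7**
Reactants: 11 (1S,4R)-4-(2,2-dimethoxyethyl)-3,5,5-trimethylcyclohex-2-en-1-yl (2-methyl-1,3-dioxolan-2-yl)acetate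
Product: 14 C11 alcohol of the ring-A fragment (Δ1; C10 quaternary; 9α-H; C8 as dioxolane), via silyl ketene acetal 12 (not isolated), via trimethylsilyl ester 13 (not isolated)
Conditions: LiN(iPr)2, Me3SiCl, THF/DMPU (4:1), −78 → 65 °C; then LiAlH4, 0 °C
Reagents that add atoms: chlorotrimethylsilane, C[Si](C)(C)Cl (silyl groups of 12 and 13 only)
Why: Ireland–Claisen rearrangement, in which C9 is delivered suprafacially to C10 on the face of the C2 oxygen (cis to the C5 chain) through a boat-like transition state (the chair is blocked by the axial 4α-methyl) with the dioxolanyl group outside and H inside, which sets 9α-H; the silyl ester is reduced in the same flask.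

**Step 8**
Reactants: 14 C11 alcohol of the ring-A fragment
Product: 15 3,11-diol of the ring-A fragment (Δ1; C3 epimers)
Conditions: SeO2 (0.5 equiv), t-BuOOH, CH2Cl2, rt
Reagents that add atoms: selenium dioxide, O=[Se]=O (oxygen of the new hydroxyl; turned over by tert-butyl hydroperoxide, CC(C)(C)OO)
Why: Selenium dioxide allylic hydroxylation (ene reaction, then [2,3]-sigmatropic shift) can act only at C3, the sole allylic C–H position, and the configuration there does not matter because C3 is oxidised in step 9.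

**Step 9**
Reactants: 15 3,11-diol of the ring-A fragment
Product: 16 1-en-3-one 11-aldehyde of the ring-A fragment
Conditions: Dess–Martin periodinane, NaHCO3, CH2Cl2, 0 °C → rt
Reagents that add atoms: none
Why: Dess–Martin oxidation of the primary and the allylic secondary hydroxyl under buffered conditions that should not epimerise C9.

**Step 10**
Reactants: 17 (3S)-5-methoxy-3-methyl-5-oxopentanoic acid
Product: 18 methyl (3R)-4-iodo-3-methylbutanoate
Conditions: PhI(OAc)2, I2, cyclohexane, hν (tungsten lamp), reflux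
Reagents that add atoms: iodine, II
Why: Suárez iododecarboxylation (radical Hunsdiecker-type reaction through the acyl hypoiodite); the stereocentre is β to the radical site and is untouched.

**Step 11**
Reactants: 18 methyl (3R)-4-iodo-3-methylbutanoate
Product: 19 [(2R)-4-methoxy-2-methyl-4-oxobutyl]triphenylphosphonium iodide
Conditions: PPh3, MeCN, reflux
Reagents that add atoms: triphenylphosphine, c1ccc(cc1)P(c1ccccc1)c1ccccc1
Why: SN2 quaternisation of the phosphine by the primary iodide.

**Step 12**
Reactants: 16 1-en-3-one 11-aldehyde of the ring-A fragment and 19 [(2R)-4-methoxy-2-methyl-4-oxobutyl]triphenylphosphonium iodide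
Product: 21 (11Z)-7,8-seco-labda-1,11-dien-3-one methyl ester (C7 acetal; C8 ketal), via ylide 20 (not isolated)
Conditions: 19, NaN(SiMe3)2, THF, −78 → 0 °C; then 16, −78 °C → rt
Reagents that add atoms: none
Why: Wittig olefination with a non-stabilised ylide; the aldehyde should react far faster than the hindered enone carbonyl, and the alkene geometry is irrelevant.

**Step 13**
Reactants: 21 (11Z)-7,8-seco-labda-1,11-dien-3-one methyl ester
Product: 22 7,8-seco-labdan-3-one methyl ester (C7 acetal; C8 ketal)
Conditions: H2 (1 atm), Pd/C, EtOAc, rt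
Reagents that add atoms: none
Why: Heterogeneous hydrogenation saturates the side-chain alkene and the enone C1=C2 bond and leaves the hindered ketone, the acetal and the ketal intact; no stereocentre is formed.

**Step 14**
Reactants: 22 7,8-seco-labdan-3-one methyl ester
Product: 24 2α-hydroxy-7,8-seco-labdan-3-one methyl ester, via potassium enolate 23 (not isolated)
Conditions: KN(SiMe3)2, THF, −78 °C; then 2-(phenylsulfonyl)-3-phenyloxaziridine, −78 °C
Reagents that add atoms: 2-(phenylsulfonyl)-3-phenyloxaziridine, O=S(=O)(c1ccccc1)N1OC1c1ccccc1; potassium bis(trimethylsilyl)amide, C[Si](C)(C)N([K])[Si](C)(C)C (K of 23)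
Why: Davis enolate oxidation, in which the ketone can enolise only toward C2 and the oxidant should approach from the α face, opposite the syn-axial 4β- and 10β-methyls, to give the equatorial 2α-hydroxy ketone.

**Step 15**
Reactants: 24 2α-hydroxy-7,8-seco-labdan-3-one methyl ester
Product: 25 2α-(4-methoxybenzyloxy)-7,8-seco-labdan-3-one methyl ester
Conditions: 4-methoxybenzyl bromide, Ag2O, CH2Cl2, rt, dark
Reagents that add atoms: 4-methoxybenzyl bromide, COc1ccc(CBr)cc1
Why: Williamson-type etherification under neutral Ag2O activation, which avoids enolisation of the α-ketol.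

**Step 16**
Reactants: 25 2α-(4-methoxybenzyloxy)-7,8-seco-labdan-3-one methyl ester
Product: 26 3α-hydroxy-2α-(4-methoxybenzyloxy)-7,8-seco-labdane methyl ester
Conditions: LiBH(s-Bu)3, THF, −78 °C
Reagents that add atoms: none
Why: Reduction with a bulky hydride, in which axial α-face attack is blocked by the axial C6 chain on C5, so hydride should arrive equatorially and give the axial 3α-alcohol, cis to the 2α-ether.

**Step 17**
Reactants: 26 3α-hydroxy-2α-(4-methoxybenzyloxy)-7,8-seco-labdane methyl ester and 27 (2S)-2-hydroxy-2-methylbutanoic acid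
Product: 29 3α-[(2S)-2-hydroxy-2-methylbutanoyloxy]-2α-(4-methoxybenzyloxy)-7,8-seco-labdane methyl ester, via mixed anhydride 28 (not isolated)
Conditions: 27, 2,4,6-trichlorobenzoyl chloride, Et3N, THF, rt; then 26, DMAP, toluene, 80 °C
Reagents that add atoms: 2,4,6-trichlorobenzoyl chloride, O=C(Cl)c1c(Cl)cc(Cl)cc1Cl (aroyl part of 28 only)
Why: Yamaguchi esterification through the mixed anhydride and DMAP acyl transfer; the tertiary hydroxyl of 27 should not compete and no stereocentre is touched.

**Step 18**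
Reactants: 29 3α-[(2S)-2-hydroxy-2-methylbutanoyloxy]-2α-(4-methoxybenzyloxy)-7,8-seco-labdane methyl ester
Product: 30 7-oxo-8-oxo-7,8-seco-labdane keto aldehyde (C7 aldehyde; C8 methyl ketone)
Conditions: PPTS, acetone/H2O (10:1), 55 °C
Reagents that add atoms: water, O
Why: Mild acid hydrolysis of the dimethyl acetal and the dioxolane should release both carbonyl groups while the 4-methoxybenzyl ether and the esters survive.

**Step 19**
Reactants: 30 7-oxo-8-oxo-7,8-seco-labdane keto aldehyde
Product: 31 methyl 3α-[(2S)-2-hydroxy-2-methylbutanoyloxy]-2α-(4-methoxybenzyloxy)labd-7-en-15-oate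
Conditions: TiCl3(DME)1.5, Zn(Cu), DME, reflux; 30 added over 30 h by syringe pump
Reagents that add atoms: none
Why: McMurry reductive carbonyl coupling, in which electron transfer from the low-valent titanium surface to the C7 aldehyde and the C8 ketone gives ketyl radicals that join to a titanium-bound C7–C8 pinacolate, which is then deoxygenated on the metal to the C7=C8 alkene. The closest known reaction type is the titanium-mediated cyclisation of 1,6-keto aldehydes to 1-substituted cyclohexenes. Ring B (C5–C10) is the only ring closed, as a six-membered carbocycle, by direct union of the two carbonyl carbons carried on the cis C5 and C10 arms of ring A. No stereocentre is created; the cis fusion (C5, C10) and C9 come from 30 and should not epimerise because the reagent is not Brønsted-basic. The step needs cyclisation to win over intermolecular pinacol coupling, which slow addition at high dilution and the cis placement of the two chains secure, and it needs the aldehyde and ketone to react in preference to the two esters, which their much faster ketyl formation secures; the alkene position is fixed by the two carbonyl carbons, so no 8(17)- or 8(9)-isomer can form.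

**Step 20**
Reactants: 31 methyl 3α-[(2S)-2-hydroxy-2-methylbutanoyloxy]-2α-(4-methoxybenzyloxy)labd-7-en-15-oate
Product: 32 3α-[(2S)-2-hydroxy-2-methylbutanoyloxy]-2α-(4-methoxybenzyloxy)labd-7-en-15-oic acid
Conditions: LiOH·H2O, THF/MeOH/H2O, 0 °C; then 1 M HCl to pH 3
Reagents that add atoms: lithium hydroxide, [Li+].[OH-]
Why: Saponification of the unhindered methyl ester should be much faster than attack on the neopentyl, α-quaternary C3 ester, and the 2-O-(4-methoxybenzyl) group blocks base-induced acyl migration.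

**Step 21**
Reactants: 32 3α-[(2S)-2-hydroxy-2-methylbutanoyloxy]-2α-(4-methoxybenzyloxy)labd-7-en-15-oic acid
Product: 33 (2R,3S,5S,9S,10R,13S)-2-hydroxy-3-{[(2S)-2-hydroxy-2-methylbutanoyl]oxy}labd-7-en-15-oic acid
Conditions: DDQ, CH2Cl2/pH 7 buffer (10:1), 0 °C → rt
Reagents that add atoms: none
Why: Oxidative cleavage of the 4-methoxybenzyl ether under buffered, non-basic conditions that should move neither the acyl group nor the trisubstituted alkene.

**Compound list**
1 | dimedone (5,5-dimethylcyclohexane-1,3-dione) | CC1(C)CC(=O)CC(=O)C1 | starting material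
2 | 3-ethoxy-5,5-dimethylcyclohex-2-en-1-one | CCOC1=CC(=O)CC(C)(C)C1 | intermediate
3 | lithium dienolate of 2 (O–Li on C1, C1=C6 and C2=C3; not isolated) | [Li]OC1=CC(C)(C)CC(OCC)=C1 | intermediate
4 | rac-6-allyl-3-ethoxy-5,5-dimethylcyclohex-2-en-1-one | CCOC1=CC(=O)C(CC=C)C(C)(C)C1 | intermediate
5 | 6-allyl-3-ethoxy-1,5,5-trimethylcyclohex-2-en-1-ol (racemic diastereomer mixture; not isolated) | CCOC1=CC(C)(O)C(CC=C)C(C)(C)C1 | intermediate
6 | rac-4-allyl-3,5,5-trimethylcyclohex-2-en-1-one | CC1=CC(=O)CC(C)(C)C1CC=C | intermediate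
7 | rac-2-(2,6,6-trimethyl-4-oxocyclohex-2-en-1-yl)acetaldehyde (not isolated) | CC1=CC(=O)CC(C)(C)C1CC=O | intermediate
8 | rac-4-(2,2-dimethoxyethyl)-3,5,5-trimethylcyclohex-2-en-1-one | COC(OC)CC1C(C)=CC(=O)CC1(C)C | intermediate
9 | (1S,4R)-4-(2,2-dimethoxyethyl)-3,5,5-trimethylcyclohex-2-en-1-ol (cis; labdane C2–O α, 5β-H) | O[C@@H]1C=C(C)[C@H](CC(OC)OC)C(C)(C)C1 | intermediate
10 | (2-methyl-1,3-dioxolan-2-yl)acetic acid | CC1(CC(=O)O)OCCO1 | starting material
11 | (1S,4R)-4-(2,2-dimethoxyethyl)-3,5,5-trimethylcyclohex-2-en-1-yl (2-methyl-1,3-dioxolan-2-yl)acetate | CC1(CC(=O)O[C@@H]2C=C(C)[C@H](CC(OC)OC)C(C)(C)C2)OCCO1 | intermediate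
12 | (Z)-O-trimethylsilyl ketene acetal of 11 (dioxolanyl cis to OSi; not isolated) | C[Si](C)(C)O/C(O[C@@H]1C=C(C)[C@H](CC(OC)OC)C(C)(C)C1)=C\C2(C)OCCO2 | intermediate
13 | trimethylsilyl ester of the rearranged acid (Δ1; 10β-CH3; 9α-H; not isolated) | C1C=C[C@@]([C@H](C2(C)OCCO2)C(=O)O[Si](C)(C)C)(C)[C@H](CC(OC)OC)C1(C)C | intermediate
14 | (2S)-2-[(1S,6R)-6-(2,2-dimethoxyethyl)-1,5,5-trimethylcyclohex-2-en-1-yl]-2-(2-methyl-1,3-dioxolan-2-yl)ethan-1-ol (labdane: Δ1, 5β-H, 9α-H, 10β-CH3, C11–OH) | C1C=C[C@@]([C@H](C2(C)OCCO2)CO)(C)[C@H](CC(OC)OC)C1(C)C | intermediate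
15 | 3-hydroxy derivative of 14 (allylic C3–OH, both epimers) | OC1C=C[C@@]([C@H](C2(C)OCCO2)CO)(C)[C@H](CC(OC)OC)C1(C)C | intermediate
16 | 1-en-3-one 11-aldehyde (5β-H, 9α-H, 10β-CH3; C7 dimethyl acetal, C8 dioxolane) | O=C1C=C[C@@]([C@H](C2(C)OCCO2)C=O)(C)[C@H](CC(OC)OC)C1(C)C | intermediate
17 | (3S)-5-methoxy-3-methyl-5-oxopentanoic acid (monomethyl (S)-3-methylglutarate) | OC(=O)C[C@H](C)CC(=O)OC | starting material
18 | methyl (3R)-4-iodo-3-methylbutanoate | IC[C@H](C)CC(=O)OC | intermediate
19 | [(2R)-4-methoxy-2-methyl-4-oxobutyl]triphenylphosphonium iodide | [I-].c1ccccc1[P+](c1ccccc1)(c1ccccc1)C[C@H](C)CC(=O)OC | intermediate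
20 | ylide from 19 (not isolated) | c1ccccc1P(c1ccccc1)(c1ccccc1)=C[C@H](C)CC(=O)OC | intermediate
21 | methyl (11Z,13R)-7,7-dimethoxy-8,8-(ethylenedioxy)-3-oxo-7,8-seco-labda-1,11-dien-15-oate (5β-H, 9α-H) | O=C1C=C[C@@]([C@H](C2(C)OCCO2)/C=C\[C@H](C)CC(=O)OC)(C)[C@H](CC(OC)OC)C1(C)C | intermediate
22 | methyl (13S)-7,7-dimethoxy-8,8-(ethylenedioxy)-3-oxo-7,8-seco-labdan-15-oate (5β-H, 9α-H) | O=C1CC[C@@]([C@H](C2(C)OCCO2)CC[C@H](C)CC(=O)OC)(C)[C@H](CC(OC)OC)C1(C)C | intermediate
23 | potassium C2=C3 enolate of 22 (not isolated) | [K]OC1=CC[C@@]([C@H](C2(C)OCCO2)CC[C@H](C)CC(=O)OC)(C)[C@H](CC(OC)OC)C1(C)C | intermediate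
24 | 2α-hydroxy derivative of 22 | O=C1[C@H](O)C[C@@]([C@H](C2(C)OCCO2)CC[C@H](C)CC(=O)OC)(C)[C@H](CC(OC)OC)C1(C)C | intermediate
25 | 2α-(4-methoxybenzyloxy) 3-ketone | O=C1[C@H](OCc3ccc(OC)cc3)C[C@@]([C@H](C2(C)OCCO2)CC[C@H](C)CC(=O)OC)(C)[C@H](CC(OC)OC)C1(C)C | intermediate
26 | 3α-hydroxy-2α-(4-methoxybenzyloxy) compound | O[C@@H]1[C@H](OCc3ccc(OC)cc3)C[C@@]([C@H](C2(C)OCCO2)CC[C@H](C)CC(=O)OC)(C)[C@H](CC(OC)OC)C1(C)C | intermediate
27 | (2S)-2-hydroxy-2-methylbutanoic acid | CC[C@](C)(O)C(=O)O | starting material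
28 | (2S)-2-hydroxy-2-methylbutanoic 2,4,6-trichlorobenzoic anhydride (not isolated) | CC[C@](C)(O)C(=O)OC(=O)c1c(Cl)cc(Cl)cc1Cl | intermediate
29 | 3α-[(2S)-2-hydroxy-2-methylbutanoyl] ester of 26 | CC[C@](C)(O)C(=O)O[C@@H]1[C@H](OCc3ccc(OC)cc3)C[C@@]([C@H](C2(C)OCCO2)CC[C@H](C)CC(=O)OC)(C)[C@H](CC(OC)OC)C1(C)C | intermediate
30 | keto aldehyde (C7 aldehyde on the C5 arm, C8 methyl ketone on C9; 5β-H, 9α-H) | CC[C@](C)(O)C(=O)O[C@@H]1[C@H](OCc2ccc(OC)cc2)C[C@@]([C@H](C(C)=O)CC[C@H](C)CC(=O)OC)(C)[C@H](CC=O)C1(C)C | intermediate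
31 | methyl 3α-[(2S)-2-hydroxy-2-methylbutanoyloxy]-2α-(4-methoxybenzyloxy)-5β,9α-H-labd-7-en-15-oate (13S) | CC[C@](C)(O)C(=O)O[C@@H]1[C@H](OCc3ccc(OC)cc3)C[C@@]2(C)[C@H](CC=C(C)[C@@H]2CC[C@H](C)CC(=O)OC)C1(C)C | intermediate
32 | 15-carboxylic acid of 31 | CC[C@](C)(O)C(=O)O[C@@H]1[C@H](OCc3ccc(OC)cc3)C[C@@]2(C)[C@H](CC=C(C)[C@@H]2CC[C@H](C)CC(=O)O)C1(C)C | intermediate
33 | (2R,3S,5S,9S,10R,13S)-2-hydroxy-3-{[(2S)-2-hydroxy-2-methylbutanoyl]oxy}labd-7-en-15-oic acid | CC[C@](C)(O)C(=O)O[C@@H]1[C@H](O)C[C@@]2(C)[C@H](CC=C(C)[C@@H]2CC[C@H](C)CC(=O)O)C1(C)C | target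

**Step count and risks**
Total: 21 steps. Longest linear sequence: 19 steps (1–9, then 12–21); steps 10 and 11 make the side-chain fragment.

Steps most likely to fail:

1. Step 17. Acyl transfer to the axial, neopentyl C3 hydroxyl (flanked by the gem-dimethyl group and the C2 ether) may be too slow, so that the activated hydroxy acid is consumed by self-condensation. Fallback, from 26 back to 29: 26 is acylated with the small and very reactive 2-oxobutanoyl chloride (pyridine, DMAP, CH2Cl2) to give the 2-oxobutanoate F1. MeTi(OiPr)3 (THF, −40 °C) should then add methyl to the ketone carbonyl only. The new carbinol centre is not expected to form selectively, so the 2′S alcohol 29 is separated from its 2′R epimer by chromatography.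

2. Step 7. The congested [3,3] shift onto the fully substituted C10 may be slower than β-elimination of the ketal-bearing enolate before silylation, and loss of ketene acetal geometry would erode the C9 configuration. Fallback, from 9 back to 14: copper-catalysed C–O coupling of 9 with (E)-2-(2-iodovinyl)-2-methyl-1,3-dioxolane (CuI, 3,4,7,8-tetramethyl-1,10-phenanthroline, Cs2CO3, toluene, 80 °C) should give the (E)-allyl vinyl ether F2. Heating (xylene, 140 °C) should bring about the aliphatic Claisen rearrangement through the same boat-like arrangement (substituent outside) to the aldehyde F3, which NaBH4 (MeOH, 0 °C) reduces to 14.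

3. Step 19. Intermolecular pinacol coupling, simple reduction of the aldehyde on the titanium surface, or attack on the ester groups during the long addition may compete with ring closure. Fallback, from 30 back to 31: double methylenation with Zn, CH2Br2 and TiCl4 (THF, 0 °C → rt) should give the vinyl/isopropenyl diene F4. Ring-closing metathesis with the second-generation Grubbs catalyst RuCl2(=CHPh)(H2IMes)(PCy3) (CH2Cl2, 40 °C) then closes the same C7=C8 bond.

**Further compounds**
F1 | step 17 | 3α-(2-oxobutanoyl) ester of 26 | CCC(=O)C(=O)O[C@@H]1[C@H](OCc3ccc(OC)cc3)C[C@@]([C@H](C2(C)OCCO2)CC[C@H](C)CC(=O)OC)(C)[C@H](CC(OC)OC)C1(C)C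
F2 | step 7 | (E)-2-(2-methyl-1,3-dioxolan-2-yl)vinyl ether of 9 | CC1(/C=C/O[C@@H]2C=C(C)[C@H](CC(OC)OC)C(C)(C)C2)OCCO1
F3 | step 7 | C11 aldehyde corresponding to 14 | C1C=C[C@@]([C@H](C2(C)OCCO2)C=O)(C)[C@H](CC(OC)OC)C1(C)C
F4 | step 19 | diene from 30 (C7 vinyl, C8 isopropenyl) | CC[C@](C)(O)C(=O)O[C@@H]1[C@H](OCc2ccc(OC)cc2)C[C@@]([C@H](C(C)=C)CC[C@H](C)CC(=O)OC)(C)[C@H](CC=C)C1(C)C
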